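**Strategy**

Everything rests on taking ring B of the naphthoquinone apart at C3–C4, C1–C2 and C1–C8a. Ring B carries four contiguous functionalised carbons, C1(=O), C2(OH), C3(CH2 side chain) and C4(=O), fused to benzo ring A. One Dötz benzannulation assembles them: the methoxy(phenyl)carbene of chromium supplies ring A and C4, a CO ligand supplies C1, and an alkynyl pinacolboronate supplies C2 (boron as a masked hydroxyl) and C3 (silyl-protected neopentyl chain). The precursor is thus a simple boron-capped alkyne made from an isobutyrate enolate. Boron oxidation and hydrolysis then give the hydroxyquinone, which is esterified with a lactate-derived epoxy enoic acid.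

Key step: step 6

Remark: ring B is numbered C1–C4 (C4a and C8a at the ring fusion) as in the target throughout, and the hydroxyquinone is written as its 2-hydroxy-1,4-dione tautomer, the same substance as the 4-hydroxy-1,2-dione first formed on hydrolysis.

**Route**

Step 1
Reactants: 1 ethyl isobutyrate (ethyl 2-methylpropanoate); 2 propargyl bromide (3-bromoprop-1-yne)
Product: 4 ethyl 2,2-dimethylpent-4-ynoate, via lithium ester enolate 3 (not isolated)
Conditions: LiN(iPr)2, THF, −78 °C; then 2, −78 °C → rt
Reagents that add atoms: none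
Why: C-alkylation of the fully substituted lithium ester enolate by a primary propargylic bromide (enolate SN2 alkylation) builds the CH2–quaternary carbon link, and the absence of a second α-hydrogen rules out dialkylation.

Step 2
Reactants: 4 ethyl 2,2-dimethylpent-4-ynoate
Product: 5 2,2-dimethylpent-4-yn-1-ol
Conditions: LiAlH4, Et2O, 0 °C → rt; aq. NaOH work-up
Reagents that add atoms: none
Why: Hydride reduction of the ester to the primary alcohol (LiAlH4 ester reduction) leaves the remote terminal alkyne alone at this temperature.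

Step 3
Reactants: 5 2,2-dimethylpent-4-yn-1-ol
Product: 6 [(2,2-dimethylpent-4-yn-1-yl)oxy]triisopropylsilane
Conditions: iPr3SiCl, imidazole, DMF, rt
Reagents that add atoms: chlorotriisopropylsilane, CC(C)[Si](Cl)(C(C)C)C(C)C
Why: Imidazole-promoted O-silylation of the primary alcohol gives an ether that withstands n-BuLi, the chromium carbene and perborate and, unlike a free hydroxyl, cannot intercept the ketene intermediate of step 6.

Step 4
Reactants: 6 [(2,2-dimethylpent-4-yn-1-yl)oxy]triisopropylsilane
Product: 9 2-[4,4-dimethyl-5-(triisopropylsilyloxy)pent-1-yn-1-yl]-4,4,5,5-tetramethyl-1,3,2-dioxaborolane, via lithium acetylide 7 (not isolated), via lithium alkynylborate 8 (not isolated)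
Conditions: n-BuLi, THF, −78 °C; iPrOBpin, −78 °C; HCl in Et2O, −78 °C → rt
Reagents that add atoms: 2-isopropoxy-4,4,5,5-tetramethyl-1,3,2-dioxaborolane, CC(C)OB1OC(C)(C)C(C)(C)O1
Why: Deprotonation of the terminal alkyne and capture of the acetylide by the alkoxyborane gives a tetracoordinate borate that anhydrous HCl collapses to the alkynyl pinacolboronate with loss of propan-2-ol (borylation of a lithium acetylide), the non-aqueous quench avoiding protodeboronation.

Step 5
Reactants: 10 hexacarbonylchromium Cr(CO)6; 11 phenyllithium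
Product: 13 pentacarbonyl[methoxy(phenyl)carbene]chromium (CO)5Cr=C(OMe)Ph, via lithium acylchromate 12 (not isolated)
Conditions: Et2O, 0 °C → rt; then Me3OBF4, CH2Cl2, 0 °C
Reagents that add atoms: trimethyloxonium tetrafluoroborate, C[O+](C)C.F[B-](F)(F)F
Why: Addition of the aryllithium to a CO ligand of zerovalent chromium gives the acylmetalate, whose hard oxygen is methylated by the oxonium salt (Fischer carbene synthesis).

Step 6
Reactants: 13 pentacarbonyl[methoxy(phenyl)carbene]chromium; 9 2-[4,4-dimethyl-5-(triisopropylsilyloxy)pent-1-yn-1-yl]-4,4,5,5-tetramethyl-1,3,2-dioxaborolane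
Product: 15 3-[2,2-dimethyl-3-(triisopropylsilyloxy)propyl]-4-methoxy-2-(4,4,5,5-tetramethyl-1,3,2-dioxaborolan-2-yl)naphthalen-1-ol, via tricarbonylchromium naphthol complex 14 (not isolated)
Conditions: THF (degassed), 50 °C, Ar; then air, Et2O, rt, filtration through SiO2
Reagents that add atoms: none
Why: Thermal loss of one CO from the 18-electron zerovalent chromium carbene 13 frees a site for alkyne 9, which inserts into the Cr=C bond (forming C3–C4); a CO ligand then inserts to give a chromium-bound vinylketene (forming C1–C2), and 6π-electrocyclisation of this dienylketene onto the ortho carbon of the phenyl group (forming C1–C8a) followed by enol tautomerisation gives the naphthol as its Cr(CO)3 complex 14, which air demetallates. The closest known reaction type is the Dötz benzannulation of aryl(alkoxy)carbene chromium complexes with internal alkynes, which has been carried out with 1-alkynyl pinacolboronates. Ring B is closed by a pericyclic 6π electrocyclic ring closure, not by a polar cyclisation, and no stereocentre is created. The selectivity needed is the orientation of alkyne insertion: the pinacolboryl group acts as the directing alkyne substituent and should end at C2 beside the new hydroxyl, with the CH2 chain at C3 beside the methoxy-bearing C4. The opposite orientation would converge later anyway, because C–B oxidation and quinone formation turn both C1 and C4 into carbonyl carbons flanking the same C2(OH)=C3(alkyl) unit. The silyl ether keeps the side-chain oxygen from trapping the ketene, and the neutral aprotic medium leaves the C–B bond intact.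

Step 7
Reactants: 15 3-[2,2-dimethyl-3-(triisopropylsilyloxy)propyl]-4-methoxy-2-(4,4,5,5-tetramethyl-1,3,2-dioxaborolan-2-yl)naphthalen-1-ol
Product: 17 3-[2,2-dimethyl-3-(triisopropylsilyloxy)propyl]-4-methoxynaphthalene-1,2-dione, via naphthalene-1,2-diol 16 (not isolated)
Conditions: NaBO3·4H2O, THF/H2O, rt; then air, EtOAc/pH 7 phosphate buffer, rt
Reagents that add atoms: sodium perborate tetrahydrate, O.O.O.O.[Na+].[O-]OB=O
Why: Perborate adds to boron and the aryl group migrates from boron to oxygen, converting C2–B into C2–OH (arylboronate oxidation), and the electron-rich 4-methoxynaphthalene-1,2-diol so formed is dehydrogenated by oxygen to the o-quinone (catechol autoxidation) while the silyl and methyl ethers stay in place.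

Step 8
Reactants: 17 3-[2,2-dimethyl-3-(triisopropylsilyloxy)propyl]-4-methoxynaphthalene-1,2-dione
Product: 18 2-hydroxy-3-[2,2-dimethyl-3-(triisopropylsilyloxy)propyl]naphthalene-1,4-dione
Conditions: 1 M NaOH, THF, 0 °C → rt, N2; then 1 M HCl to pH 3
Reagents that add atoms: sodium hydroxide, [Na+].[OH-]
Why: Hydroxide adds at C4 of the vinylogous ester and expels methoxide (addition–elimination, vinylogous ester saponification), and the 4-hydroxy-1,2-dione tautomerises to the 2-hydroxy-1,4-dione, whose anion resists further attack while the silyl ether is stable to base.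

Step 9
Reactants: 18 2-hydroxy-3-[2,2-dimethyl-3-(triisopropylsilyloxy)propyl]naphthalene-1,4-dione
Product: 19 2-hydroxy-3-(3-hydroxy-2,2-dimethylpropyl)naphthalene-1,4-dione
Conditions: Bu4NF, THF, 0 °C → rt; then 0.5 M HCl to pH 3–4, 0 °C
Reagents that add atoms: none
Why: Fluoride cleaves the Si–O bond (desilylation) while the quinone sits as its delocalised enolate, so the liberated alkoxide cannot add to ring B and close a pyran, which is why hydrolysis precedes this step.

Step 10
Reactants: 20 methyl (R)-lactate
Product: 21 methyl (R)-2-(benzyloxy)propanoate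
Conditions: benzyl 2,2,2-trichloroacetimidate, CF3SO3H (cat.), cyclohexane/CH2Cl2, rt
Reagents that add atoms: benzyl 2,2,2-trichloroacetimidate, N=C(OCc1ccccc1)C(Cl)(Cl)Cl
Why: Acid-catalysed O-benzylation with the trichloroacetimidate needs no base, so the α-stereocentre keeps its (R) configuration, and the benzyl ether is chosen because it can chelate magnesium in step 13.

Step 11
Reactants: 21 methyl (R)-2-(benzyloxy)propanoate
Product: 22 (R)-2-(benzyloxy)-N-methoxy-N-methylpropanamide
Conditions: MeNHOMe·HCl, iPrMgCl, THF, −20 °C → 0 °C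
Reagents that add atoms: N,O-dimethylhydroxylamine hydrochloride, CNOC.Cl
Why: The chloromagnesium amide formed in the flask converts the ester into the Weinreb amide by direct aminolysis at a temperature at which the α-alkoxy stereocentre does not epimerise.

Step 12
Reactants: 22 (R)-2-(benzyloxy)-N-methoxy-N-methylpropanamide
Product: 23 (R)-3-(benzyloxy)butan-2-one
Conditions: MeMgBr, THF, 0 °C; aq. NH4Cl
Reagents that add atoms: methylmagnesium bromide, C[Mg]Br
Why: Weinreb ketone synthesis, in which the magnesium-chelated tetrahedral adduct survives until work-up, so that only one methyl group is delivered and the stereocentre is untouched.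

Step 13
Reactants: 23 (R)-3-(benzyloxy)butan-2-one; 24 but-3-en-1-ylmagnesium bromide
Product: 25 (2R,3R)-2-(benzyloxy)-3-methylhept-6-en-3-ol
Conditions: THF, −78 °C; aq. NH4Cl
Reagents that add atoms: none
Why: Chelation-controlled Grignard addition (Cram-chelate model), in which magnesium holds the carbonyl and benzyloxy oxygens in a five-membered chelate and the butenyl group enters from the face carrying the α-hydrogen instead of the α-methyl, setting the tertiary carbinol centre as (3R).

Step 14
Reactants: 25 (2R,3R)-2-(benzyloxy)-3-methylhept-6-en-3-ol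
Product: 26 (2R,3R)-3-methylhept-6-ene-2,3-diol
Conditions: Na, NH3(l), THF, −78 °C; then NH4Cl
Reagents that add atoms: none
Why: Dissolving-metal cleavage of the benzylic C–O bond (reductive debenzylation) frees the secondary alcohol, while the isolated terminal alkene, which hydrogenolysis would saturate, and both stereocentres stay intact.

Step 15
Reactants: 26 (2R,3R)-3-methylhept-6-ene-2,3-diol
Product: 28 (2R,3S)-2-(but-3-en-1-yl)-2,3-dimethyloxirane, via secondary mesylate 27 (not isolated)
Conditions: MeSO2Cl, pyridine, CH2Cl2, 0 °C; then K2CO3, MeOH, rt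
Reagents that add atoms: none
Why: Sulfonylation selects the secondary over the tertiary hydroxyl and the tertiary alkoxide then displaces the mesylate from the rear (intramolecular Williamson-type SN2 epoxide closure), which inverts the lactate-derived carbon to (3S), leaves the quaternary carbon (2R) and places the butenyl chain cis to the C3 methyl group.

Step 16
Reactants: 28 (2R,3S)-2-(but-3-en-1-yl)-2,3-dimethyloxirane; 29 ethyl 2-(triphenylphosphoranylidene)propanoate
Product: 32 ethyl (E)-5-[(2R,3S)-2,3-dimethyloxiran-2-yl]-2-methylpent-2-enoate, via ozonide 30 (not isolated), via epoxy aldehyde 31 (not isolated)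
Conditions: O3, CH2Cl2, −78 °C; PPh3, −78 °C → rt; then 29 (excess), rt
Reagents that add atoms: none
Why: Ozonolysis with a neutral phosphine reduction unmasks the volatile aldehyde without acid that could open the epoxide, and the ester-stabilised ylide then gives the (E)-trisubstituted enoate (Wittig olefination), the ylide being used in excess because formaldehyde forms alongside.

Step 17
Reactants: 32 ethyl (E)-5-[(2R,3S)-2,3-dimethyloxiran-2-yl]-2-methylpent-2-enoate
Product: 33 (E)-5-[(2R,3S)-2,3-dimethyloxiran-2-yl]-2-methylpent-2-enoic acid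
Conditions: LiOH·H2O, THF/MeOH/H2O, rt; then 10% aq. citric acid to pH 4, 0 °C
Reagents that add atoms: lithium hydroxide monohydrate, O.[Li+].[OH-]
Why: Saponification of the ethyl ester by hydroxide leaves the unactivated trisubstituted epoxide and the alkene geometry untouched, and the cold, weakly acidic work-up avoids acid-induced epoxide opening.

Step 18
Reactants: 33 (E)-5-[(2R,3S)-2,3-dimethyloxiran-2-yl]-2-methylpent-2-enoic acid; 19 2-hydroxy-3-(3-hydroxy-2,2-dimethylpropyl)naphthalene-1,4-dione
Product: 35 rhinacanthin G (3-(3-hydroxy-1,4-dioxo-1,4-dihydronaphthalen-2-yl)-2,2-dimethylpropyl (E)-5-[(2R,3S)-2,3-dimethyloxiran-2-yl]-2-methylpent-2-enoate), via mixed anhydride 34 (not isolated)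
Conditions: 2,4,6-Cl3C6H2COCl, Et3N, THF, rt; then 19, 4-(dimethylamino)pyridine, toluene, rt; pH 4 buffer work-up
Reagents that add atoms: none
Why: Yamaguchi esterification, in which the pyridine catalyst attacks the unhindered enoyl carbonyl of the mixed anhydride and the acylpyridinium acylates the primary neopentyl alcohol, while the enolic C2–OH is a poorly nucleophilic vinylogous carboxylate whose O-acyl form is itself an acyl donor, so the alkyl ester should be the end point and no stereocentre is involved.

**Compound list**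

1 | ethyl isobutyrate (ethyl 2-methylpropanoate) | CCOC(=O)C(C)C | starting material
2 | propargyl bromide (3-bromoprop-1-yne) | C#CCBr | starting material
3 | lithium enolate of ethyl isobutyrate (lithium 1-ethoxy-2-methylprop-1-en-1-olate) | CCOC([O-])=C(C)C.[Li+] | intermediate
4 | ethyl 2,2-dimethylpent-4-ynoate | CCOC(=O)C(C)(C)CC#C | intermediate
5 | 2,2-dimethylpent-4-yn-1-ol | OCC(C)(C)CC#C | intermediate
6 | [(2,2-dimethylpent-4-yn-1-yl)oxy]triisopropylsilane | CC(C)[Si](C(C)C)(C(C)C)OCC(C)(C)CC#C | intermediate
7 | lithium acetylide of 6 ([4,4-dimethyl-5-(triisopropylsilyloxy)pent-1-yn-1-yl]lithium) | [Li]C#CCC(C)(C)CO[Si](C(C)C)(C(C)C)C(C)C | intermediate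
8 | lithium alkynyl(isopropoxy)pinacolborate (tetracoordinate boron carrying the alkynyl group of 7, isopropoxy and pinacolato) | [Li+].CC(C)O[B-]1(C#CCC(C)(C)CO[Si](C(C)C)(C(C)C)C(C)C)OC(C)(C)C(C)(C)O1 | intermediate
9 | 2-[4,4-dimethyl-5-(triisopropylsilyloxy)pent-1-yn-1-yl]-4,4,5,5-tetramethyl-1,3,2-dioxaborolane | CC(C)[Si](C(C)C)(C(C)C)OCC(C)(C)CC#CB1OC(C)(C)C(C)(C)O1 | intermediate
10 | hexacarbonylchromium, Cr(CO)6 | O=C=[Cr](=C=O)(=C=O)(=C=O)(=C=O)=C=O | starting material
11 | phenyllithium | [Li]c1ccccc1 | starting material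
12 | lithium pentacarbonyl(benzoyl)chromate, Li[(CO)5Cr–C(O)Ph] | [Li+].[O-]C(c1ccccc1)=[Cr](=C=O)(=C=O)(=C=O)(=C=O)=C=O | intermediate
13 | pentacarbonyl[methoxy(phenyl)carbene]chromium, (CO)5Cr=C(OMe)Ph | COC(c1ccccc1)=[Cr](=C=O)(=C=O)(=C=O)(=C=O)=C=O | intermediate
14 | tricarbonylchromium complex of naphthol 15, Cr(CO)3 bound η6 to ring B (written as two unlinked parts) | COc1c(CC(C)(C)CO[Si](C(C)C)(C(C)C)C(C)C)c(B2OC(C)(C)C(C)(C)O2)c(O)c2ccccc12.O=C=[Cr](=C=O)=C=O | intermediate
15 | 3-[2,2-dimethyl-3-(triisopropylsilyloxy)propyl]-4-methoxy-2-(4,4,5,5-tetramethyl-1,3,2-dioxaborolan-2-yl)naphthalen-1-ol | COc1c(CC(C)(C)CO[Si](C(C)C)(C(C)C)C(C)C)c(B2OC(C)(C)C(C)(C)O2)c(O)c2ccccc12 | intermediate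
16 | 3-[2,2-dimethyl-3-(triisopropylsilyloxy)propyl]-4-methoxynaphthalene-1,2-diol | COc1c(CC(C)(C)CO[Si](C(C)C)(C(C)C)C(C)C)c(O)c(O)c2ccccc12 | intermediate
17 | 3-[2,2-dimethyl-3-(triisopropylsilyloxy)propyl]-4-methoxynaphthalene-1,2-dione | COC1=C(CC(C)(C)CO[Si](C(C)C)(C(C)C)C(C)C)C(=O)C(=O)c2ccccc12 | intermediate
18 | 2-hydroxy-3-[2,2-dimethyl-3-(triisopropylsilyloxy)propyl]naphthalene-1,4-dione | CC(C)[Si](C(C)C)(C(C)C)OCC(C)(C)CC1=C(O)C(=O)c2ccccc2C1=O | intermediate
19 | 2-hydroxy-3-(3-hydroxy-2,2-dimethylpropyl)naphthalene-1,4-dione | OCC(C)(C)CC1=C(O)C(=O)c2ccccc2C1=O | intermediate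
20 | methyl (R)-lactate (methyl (R)-2-hydroxypropanoate) | C[C@@H](O)C(=O)OC | starting material
21 | methyl (R)-2-(benzyloxy)propanoate | COC(=O)[C@@H](C)OCc1ccccc1 | intermediate
22 | (R)-2-(benzyloxy)-N-methoxy-N-methylpropanamide | CON(C)C(=O)[C@@H](C)OCc1ccccc1 | intermediate
23 | (R)-3-(benzyloxy)butan-2-one | CC(=O)[C@@H](C)OCc1ccccc1 | intermediate
24 | but-3-en-1-ylmagnesium bromide | C=CCC[Mg]Br | starting material
25 | (2R,3R)-2-(benzyloxy)-3-methylhept-6-en-3-ol | C=CCC[C@@](C)(O)[C@@H](C)OCc1ccccc1 | intermediate
26 | (2R,3R)-3-methylhept-6-ene-2,3-diol | C=CCC[C@@](C)(O)[C@@H](C)O | intermediate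
27 | (2R,3R)-3-hydroxy-3-methylhept-6-en-2-yl methanesulfonate | C=CCC[C@@](C)(O)[C@@H](C)OS(C)(=O)=O | intermediate
28 | (2R,3S)-2-(but-3-en-1-yl)-2,3-dimethyloxirane (butenyl chain cis to the C3 methyl) | C=CCC[C@@]1(C)O[C@H]1C | intermediate
29 | ethyl 2-(triphenylphosphoranylidene)propanoate | CCOC(=O)C(C)=P(c1ccccc1)(c1ccccc1)c1ccccc1 | starting material
30 | 3-{2-[(2R,3S)-2,3-dimethyloxiran-2-yl]ethyl}-1,2,4-trioxolane (ozonide, both epimers at the trioxolane carbon) | C1(CC[C@@]2(C)O[C@H]2C)OCOO1 | intermediate
31 | 3-[(2R,3S)-2,3-dimethyloxiran-2-yl]propanal | O=CCC[C@@]1(C)O[C@H]1C | intermediate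
32 | ethyl (E)-5-[(2R,3S)-2,3-dimethyloxiran-2-yl]-2-methylpent-2-enoate | C/C(=C\CC[C@@]1(C)O[C@H]1C)C(=O)OCC | intermediate
33 | (E)-5-[(2R,3S)-2,3-dimethyloxiran-2-yl]-2-methylpent-2-enoic acid | C/C(=C\CC[C@@]1(C)O[C@H]1C)C(=O)O | intermediate
34 | mixed anhydride of 33 with 2,4,6-trichlorobenzoic acid | C/C(=C\CC[C@@]1(C)O[C@H]1C)C(=O)OC(=O)c1c(Cl)cc(Cl)cc1Cl | intermediate
35 | rhinacanthin G, 3-(3-hydroxy-1,4-dioxo-1,4-dihydronaphthalen-2-yl)-2,2-dimethylpropyl (E)-5-[(2R,3S)-2,3-dimethyloxiran-2-yl]-2-methylpent-2-enoate | C/C(=C\CC[C@@]1(C)O[C@H]1C)C(=O)OCC(C)(C)CC1=C(O)C(=O)c2ccccc2C1=O | target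

**Step count and risks**

Total step count: 18. Longest linear sequence: 9 steps (steps 1–4, 6–9 and 18 from ethyl isobutyrate; the lactate line, steps 10–18, is equally long).

Steps most likely to fail:

Step 6. The hindered boron-bearing alkyne may insert slowly or with mixed orientation, the vinylketene may be diverted before ring closure, and the C–B bond may be lost by protodeboronation during demetallation. Fallback: setting out from alkyne 6 and carbene complex 13, the benzannulation is run without boron (THF, 50 °C, then air). A terminal alkyne should place its substituent beside the new hydroxyl and give 2-[2,2-dimethyl-3-(triisopropylsilyloxy)propyl]-4-methoxynaphthalen-1-ol F1. Oxidation with (NH4)2Ce(NO3)6 (tetravalent cerium) in MeCN/H2O should give 2-[2,2-dimethyl-3-(triisopropylsilyloxy)propyl]naphthalene-1,4-dione F2. Nucleophilic epoxidation with H2O2/Na2CO3 should give 1a-[2,2-dimethyl-3-(triisopropylsilyloxy)propyl]-1a,7a-dihydronaphtho[2,3-b]oxirene-2,7-dione F3. Dilute NaOH (opening of the epoxide at its CH carbon and loss of water), then acidification, should bring the route back at 18.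

Step 18. Acylation may go to the enolic oxygen in competition with the hindered neopentyl alcohol, and acyl transfer from that oxygen to the alcohol may be incomplete. Fallback: setting out from 19, the acidic enol alone is methylated with Me3SiCHN2 in toluene/MeOH to 2-(3-hydroxy-2,2-dimethylpropyl)-3-methoxynaphthalene-1,4-dione F4. The alcohol is then esterified with 33 under the same mixed-anhydride conditions to 3-(3-methoxy-1,4-dioxo-1,4-dihydronaphthalen-2-yl)-2,2-dimethylpropyl (E)-5-[(2R,3S)-2,3-dimethyloxiran-2-yl]-2-methylpent-2-enoate F5. The vinylogous methyl ester is cleaved with cold dilute LiOH, which should spare the much slower hindered enoate ester and the epoxide, and the route comes back at 35.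

Step 7. The electron-rich catechol or the o-quinone may be over-oxidised by peroxide in the basic medium while air is admitted. Fallback: setting out from 15, the quinone is made first with (NH4)2Ce(NO3)6 in MeCN/H2O at 0 °C, which should give 2-[2,2-dimethyl-3-(triisopropylsilyloxy)propyl]-3-(4,4,5,5-tetramethyl-1,3,2-dioxaborolan-2-yl)naphthalene-1,4-dione F6. Peroxide-free oxidation of the C–B bond with trimethylamine N-oxide in THF, then water, should give 18 directly, so that step 8 is not needed.

**Further compounds**

F1 | step 6 | 2-[2,2-dimethyl-3-(triisopropylsilyloxy)propyl]-4-methoxynaphthalen-1-ol | COc1cc(CC(C)(C)CO[Si](C(C)C)(C(C)C)C(C)C)c(O)c2ccccc12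
F2 | step 6 | 2-[2,2-dimethyl-3-(triisopropylsilyloxy)propyl]naphthalene-1,4-dione | CC(C)[Si](C(C)C)(C(C)C)OCC(C)(C)CC1=CC(=O)c2ccccc2C1=O
F3 | step 6 | 1a-[2,2-dimethyl-3-(triisopropylsilyloxy)propyl]-1a,7a-dihydronaphtho[2,3-b]oxirene-2,7-dione (racemic) | CC(C)[Si](C(C)C)(C(C)C)OCC(C)(C)CC12OC1C(=O)c1ccccc1C2=O
F4 | step 18 | 2-(3-hydroxy-2,2-dimethylpropyl)-3-methoxynaphthalene-1,4-dione | COC1=C(CC(C)(C)CO)C(=O)c2ccccc2C1=O
F5 | step 18 | 3-(3-methoxy-1,4-dioxo-1,4-dihydronaphthalen-2-yl)-2,2-dimethylpropyl (E)-5-[(2R,3S)-2,3-dimethyloxiran-2-yl]-2-methylpent-2-enoate | C/C(=C\CC[C@@]1(C)O[C@H]1C)C(=O)OCC(C)(C)CC1=C(OC)C(=O)c2ccccc2C1=O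
F6 | step 7 | 2-[2,2-dimethyl-3-(triisopropylsilyloxy)propyl]-3-(4,4,5,5-tetramethyl-1,3,2-dioxaborolan-2-yl)naphthalene-1,4-dione | CC(C)[Si](C(C)C)(C(C)C)OCC(C)(C)CC1=C(B2OC(C)(C)C(C)(C)O2)C(=O)c2ccccc2C1=O
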